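**Plan**

- Retrosynthetic cuts: first the epoxide oxygen, the two ester groups, C11=C13, the lactone O–C12 bond and C4–C15, back to a ten-membered C4 ketone. Then the ring bond C2–C3, reopened with an O–C(=O) spacer to a twelve-membered allyl β-keto lactone. Then O–C2 (acylketene), C5–C6 (vinylogous aldol), C7–C11 (alkylation) and C9–C10 (alkenyl copper + epoxide).
- Forward order: the acyclic C2–C1=C10–C9–C8–C7(C11–C12)–C6 chain is built, the dioxinone (C3–C5) is added, the twelve-membered lactone is closed, and palladium-mediated loss of CO2 contracts it to the carbocycle. C15, the γ-lactone, the exo-methylene, the esters and the epoxide follow.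
- Enabling feature: C2 is allylic to the (E)-C1=C10 bond, and the oxygen-bearing C3 lies next to C4, which can be a ketone because the C4=C5/C15 unit can be made from it through an enol triflate. A C2–O–C(=O)–C3 bridge is therefore an allyl β-keto ester.
- Stereochemistry: C8 is bought (ethyl (S)-4-chloro-3-hydroxybutanoate). C7 comes from a Fráter–Seebach alkylation (anti to O8), C6 from a Felkin/1,3-anti vinylogous Mukaiyama aldol, C3 from a CBS reduction. 1(10)E comes from syn-hydrozirconation, 4Z from the ring E(O)-enolate and a stereoretentive Stille coupling, and C1/C10 from peripheral peracid attack.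

Key step: step 15

Remark 1: locants follow germacranolide numbering (ring C1–C10; C11, C12 (C=O) and C13 (=CH2) in the lactone; C14 is the methyl on C10; C15 is the CH2OH on C4). PMB = 4-methoxybenzyl, NAP = 2-naphthylmethyl.
Remark 2: compounds 24–37 are carried as mixtures of C3 epimers; C3 is erased in step 22 and set in step 23, so their SMILES leave C3 undefined.

**Route**

Step 1
Reactants: 1 but-2-yn-1-ol
Product: 2 1-[(but-2-yn-1-yloxy)methyl]-4-methoxybenzene
Conditions: NaH, PMBCl, Bu4NI (cat.), THF, 0 °C to rt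
Reagents that add atoms: 4-methoxybenzyl chloride (COc1ccc(CCl)cc1)
Why: Williamson etherification of the propargylic alkoxide should mask the future C2 hydroxyl for the organometallic and Lewis acid steps.

Step 2
Reactants: 2 1-[(but-2-yn-1-yloxy)methyl]-4-methoxybenzene
Product: 4 1-({[(2E)-3-iodobut-2-en-1-yl]oxy}methyl)-4-methoxybenzene, via alkenylzirconocene 3 (not isolated)
Conditions: Cp2Zr(H)Cl (1.5 equiv), THF, rt to 40 °C; then I2, 0 °C
Reagents that add atoms: iodine (II)
Why: syn-hydrozirconation with the Schwartz reagent should place zirconium on the less hindered methyl-bearing carbon after equilibration, and iodinolysis with retention should give the (E)-iodide that becomes the 1(10)E alkene.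

Step 3
Reactants: 5 ethyl (3S)-4-chloro-3-hydroxybutanoate
Product: 6 ethyl [(2S)-oxiran-2-yl]acetate
Conditions: Ag2O, DME, 60 °C, dark
Reagents that add atoms: none
Why: silver-assisted intramolecular Williamson closure should form the epoxide without touching the carbinol centre (the future C8) and without the E1cB opening to the hydroxycrotonate that a strong base would cause.

Step 4
Reactants: 4 1-({[(2E)-3-iodobut-2-en-1-yl]oxy}methyl)-4-methoxybenzene; 6 ethyl [(2S)-oxiran-2-yl]acetate
Product: 9 ethyl (3R,5E)-3-hydroxy-7-[(4-methoxybenzyl)oxy]-5-methylhept-5-enoate, via alkenyllithium 7 (not isolated), via alkenylmagnesium bromide 8 (not isolated)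
Conditions: t-BuLi (2 equiv), Et2O, −78 °C; MgBr2·OEt2; then 6, CuI (10 mol %), THF, −40 to −20 °C
Reagents that add atoms: none
Why: iodine–lithium exchange with retention, transmetalation and copper-catalysed SN2 opening of the epoxide at its CH2 terminus should form C9–C10, tolerate the ester at low temperature and leave the C8 configuration and the E geometry intact.

Step 5
Reactants: 9 ethyl (3R,5E)-3-hydroxy-7-[(4-methoxybenzyl)oxy]-5-methylhept-5-enoate; 10 tert-butyl bromoacetate
Product: 12 4-tert-butyl 1-ethyl (2R)-2-[(1R,3E)-1-hydroxy-5-[(4-methoxybenzyl)oxy]-3-methylpent-3-en-1-yl]butanedioate, via dianion 11 (not isolated)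
Conditions: LDA (2.2 equiv), THF, −78 to −20 °C; then 10, DMPU, −78 to −40 °C
Reagents that add atoms: none
Why: in the Fráter–Seebach alkylation the chelated alkoxide enolate should be alkylated on the face anti to the C8 substituent, which sets C7 (C11 anti to O8).

Step 6
Reactants: 12 4-tert-butyl 1-ethyl (2R)-2-[(1R,3E)-1-hydroxy-5-[(4-methoxybenzyl)oxy]-3-methylpent-3-en-1-yl]butanedioate
Product: 13 C8 2-naphthylmethyl ether of 12
Conditions: 2-naphthylmethyl trichloroacetimidate, TfOH (cat.), CH2Cl2/cyclohexane, 0 °C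
Reagents that add atoms: 2-naphthylmethyl 2,2,2-trichloroacetimidate (N=C(OCc1ccc2ccccc2c1)C(Cl)(Cl)Cl)
Why: acid-catalysed imidate O-alkylation should protect the β-hydroxy ester without the retro-aldol that a basic benzylation risks, and the NAP ether is later removable by DDQ after the PMB ethers.

Step 7
Reactants: 13 C8 2-naphthylmethyl ether of 12
Product: 14 tert-butyl (3R,4R,6E)-3-formyl-8-[(4-methoxybenzyl)oxy]-6-methyl-4-(naphthalen-2-ylmethoxy)oct-6-enoate
Conditions: DIBAL-H (1.05 equiv), CH2Cl2, −78 °C; Rochelle salt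
Reagents that add atoms: none
Why: the aluminium hemiacetal from the ethyl ester should survive at −78 °C and give the C6 aldehyde on work-up, while the bulky tert-butyl ester is reduced much more slowly.

Step 8
Reactants: 15 2,2,6-trimethyl-4H-1,3-dioxin-4-one
Product: 17 2,2-dimethyl-6-methylidene-4-(trimethylsilyloxy)-1,3-diox-4-ene, via lithium dienolate 16 (not isolated)
Conditions: LDA, THF, −78 °C; then TMSCl
Reagents that add atoms: chlorotrimethylsilane (C[Si](C)(C)Cl)
Why: γ-deprotonation of the vinylogous ester and O-silylation should give the silyl dienol ether that carries C3, C4, C5 and the carbon later lost as CO2.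

Step 9
Reactants: 14 tert-butyl (3R,4R,6E)-3-formyl-8-[(4-methoxybenzyl)oxy]-6-methyl-4-(naphthalen-2-ylmethoxy)oct-6-enoate; 17 2,2-dimethyl-6-methylidene-4-(trimethylsilyloxy)-1,3-diox-4-ene
Product: 18 δ-hydroxy dioxinone (C5–C6 aldol adduct with 6,7-syn and 6,8-anti configuration)
Conditions: BF3·OEt2, CH2Cl2, −78 °C
Reagents that add atoms: none
Why: in this vinylogous Mukaiyama aldol at the γ-carbon, Felkin–Anh control from C7 and 1,3-anti induction from the β-arylmethyl ether at C8 reinforce each other in the 7,8-anti aldehyde and should set C6.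

Step 10
Reactants: 18 δ-hydroxy dioxinone
Product: 19 C6 triethylsilyl ether of 18
Conditions: TESCl, imidazole, DMF, 0 °C
Reagents that add atoms: chlorotriethylsilane (CC[Si](Cl)(CC)CC)
Why: silylation should stop the C6 hydroxyl from trapping the acylketene (six-membered lactone) and make C6–O a poor leaving group for the later enolate chemistry.

Step 11
Reactants: 19 C6 triethylsilyl ether of 18
Product: 20 C2 allylic alcohol (19 without the PMB group)
Conditions: DDQ (1.2 equiv), CH2Cl2/pH 7 buffer, 0 °C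
Reagents that add atoms: none
Why: DDQ oxidises the electron-rich PMB ether much faster than the NAP ether, so only the C2 hydroxyl should be freed.

Step 12
Reactants: 20 C2 allylic alcohol
Product: 22 twelve-membered β-keto lactone (ring O–C(=O)–C3H2–C4(=O)–C5H2–C6–C7–C8–C9H2–C10(Me)=C1H–C2H2), via acylketene 21 (not isolated)
Conditions: toluene, 110 °C, slow addition to 0.5 mM
Reagents that add atoms: none
Why: retro-hetero-Diels–Alder loss of acetone gives an acylketene that the C2 hydroxyl should trap within the molecule, a known acylketene macrolactonisation that closes the unstrained twelve-membered ring.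

Step 13
Reactants: 22 twelve-membered β-keto lactone
Product: 23 α-diazo β-keto lactone
Conditions: 4-acetamidobenzenesulfonyl azide, Et3N, MeCN, 0 °C to rt
Reagents that add atoms: 4-acetamidobenzenesulfonyl azide (CC(=O)Nc1ccc(cc1)S(=O)(=O)N=[N+]=[N-])
Why: Regitz diazo transfer is specific for the doubly activated C3 methylene.

Step 14
Reactants: 23 α-diazo β-keto lactone
Product: 24 α-(4-methoxybenzyloxy) β-keto lactone (C3 epimers)
Conditions: Rh2(OAc)4 (1 mol %), 4-methoxybenzyl alcohol (5 equiv), CH2Cl2, 40 °C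
Reagents that add atoms: 4-methoxybenzyl alcohol (COc1ccc(CO)cc1)
Why: rhodium carbenoid O–H insertion into the excess alcohol should install the C3 oxygen, and transannular cyclopropanation of C1=C10 would require a strained fused eight-membered ring.

Step 15
Reactants: 24 α-(4-methoxybenzyloxy) β-keto lactone
Product: 25 ten-membered ketone (germacr-1(10)-en-4-one core without C15; 3-OPMB, 6-OTES, 8-ONAP, C7–CH2CO2tBu)
Conditions: Pd(PPh3)4 (10 mol %), dry THF, 40 °C, 2 mM
Reagents that add atoms: none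
Why: Proposed new method: Pd(0) should ionise the allylic C2–O bond of the lactone to a π-allyl (C2–C1–C10) palladium β-keto carboxylate, which loses CO2 to an α-alkoxy palladium enolate on the same metal, and C–C bond formation at the unsubstituted terminus C2 joins C2 to C3, so that the O–C(=O) unit leaves the ring and the twelve-membered lactone becomes the ten-membered carbocycle. The closest known reaction type is the Tsuji–Saegusa decarboxylative allylation of acyclic allyl β-keto esters (α-alkoxy ones included), and medium rings are known to close by intramolecular Tsuji–Trost alkylation; new here is that the carbon dioxide is excised from a macrolactone. The ten-membered ring closes by collapse of the enolate/π-allyl pair held on one palladium, formally a ten-membered closure by attack on the primary allyl terminus whose entropic cost is paid by the preformed lactone. C3 is the only new stereocentre; it lies α to the ketone, is not controlled here, and is erased in step 22 and reset in step 23. The step needs attack at C2 and not at C10 (fully substituted; it would give an eight-membered ring), C- over O-allylation (an O-allyl enol ether would re-ionise), retention of the 1(10)E geometry (syn/anti exchange would need an η1 complex at the tertiary C10), and coupling faster than protonation of the enolate, which the dry, neutral, proton-free medium should secure.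

Step 16
Reactants: 25 ten-membered ketone
Product: 27 C4 enol triflate (4E ring alkene C4=C5), via potassium enolate 26 (not isolated)
Conditions: KHMDS (1.1 equiv), THF, −78 °C; then PhNTf2, −78 to −40 °C
Reagents that add atoms: N-phenylbis(trifluoromethanesulfonimide) (O=S(=O)(N(c1ccccc1)S(=O)(=O)C(F)(F)F)C(F)(F)F)
Why: kinetic deprotonation should occur at the C5 methylene, away from the alkoxy-bearing C3, and give the E(O)-enolate (ring-cis alkene, C3 cis to C6), which the triflate fixes as the 4E geometry; the β-silyloxy group should not eliminate at −78 °C.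

Step 17
Reactants: 27 C4 enol triflate
Product: 29 6,12-olide enol triflate (trans-fused γ-lactone), via hydroxy ester 28 (not isolated)
Conditions: CSA (cat.), MeOH/CH2Cl2, 0 °C; then CSA (cat.), CH2Cl2, rt
Reagents that add atoms: none
Why: acid methanolysis removes the TES ether and the γ-hydroxy tert-butyl ester should lactonise (5-exo-trig acyl substitution) under acid catalysis, where silyl migration from O8 cannot compete and the electron-poor enol triflate keeps the allylic C6–OH from ionising.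

Step 18
Reactants: 29 6,12-olide enol triflate; 30 (tributylstannyl)methanol
Product: 31 15-hydroxy lactone (C4–CH2OH; 4Z)
Conditions: Pd2(dba)3 (5 mol %), AsPh3, LiCl, NMP, 50 °C
Reagents that add atoms: none
Why: Stille coupling of the enol triflate with the hydroxymethylstannane proceeds with retention of alkene geometry and should install C15 at the alcohol oxidation level; the mild temperature guards against Cope rearrangement of the 1,5-diene.

Step 19
Reactants: 31 15-hydroxy lactone
Product: 32 15-O-tert-butyldimethylsilyl ether of 31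
Conditions: TBSCl, imidazole, DMF, rt
Reagents that add atoms: tert-butyldimethylsilyl chloride (CC(C)(C)[Si](C)(C)Cl)
Why: silylation of the primary alcohol keeps C15–OH out of the later oxidation and acylation steps.

Step 20
Reactants: 32 15-O-tert-butyldimethylsilyl ether
Product: 36 α-methylene lactone (C11=C13), via lithium enolate 33 (not isolated), via Mannich base 34 (not isolated), via ammonium iodide 35 (not isolated)
Conditions: LDA (1.3 equiv), THF, −78 °C; Eschenmoser's salt, −78 to 0 °C; then MeI, MeOH; then aq. NaHCO3, rt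
Reagents that add atoms: Eschenmoser's salt (C=[N+](C)C.[I-])
Why: Mannich reaction of the lactone enolate, N-methylation and E1cB loss of trimethylamine is the standard α-methylenation; C7 is not enolisable and keeps its configuration.

Step 21
Reactants: 36 α-methylene lactone
Product: 37 C3 allylic alcohol (C3 epimers)
Conditions: DDQ (1.3 equiv), CH2Cl2/pH 7 buffer, 0 °C
Reagents that add atoms: none
Why: oxidative cleavage of the PMB ether by DDQ should again leave the slower NAP ether at C8 in place.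

Step 22
Reactants: 37 C3 allylic alcohol
Product: 38 C3 enone (C3=O conjugated with C4=C5)
Conditions: Dess–Martin periodinane, NaHCO3, CH2Cl2, 0 °C
Reagents that add atoms: none
Why: buffered Dess–Martin oxidation converges both C3 epimers on one enone without base that could open the γ-acyloxy enone.

Step 23
Reactants: 38 C3 enone
Product: 39 (3S)-allylic alcohol
Conditions: (R)-Me-CBS (0.5 equiv), catecholborane, toluene, −78 °C
Reagents that add atoms: none
Why: in the Corey–Bakshi–Shibata 1,2-reduction the α-substituted alkenyl side acts as the large group and the C2 methylene as the small one, so the (R)-catalyst should deliver hydride to give the 3S carbinol under reagent control.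

Step 24
Reactants: 39 (3S)-allylic alcohol
Product: 40 3-O-acetate of 39
Conditions: Ac2O, DMAP (cat.), pyridine, CH2Cl2, 0 °C
Reagents that add atoms: acetic anhydride (CC(=O)OC(C)=O)
Why: acylation of the only free hydroxyl proceeds with retention at C3.

Step 25
Reactants: 40 3-O-acetate
Product: 41 C8 alcohol (40 without the NAP group)
Conditions: DDQ (3 equiv), CH2Cl2/H2O, rt
Reagents that add atoms: none
Why: the NAP ether is cleaved by excess DDQ under neutral conditions that should leave the acetate, the silyl ether and both acrylate-type alkenes untouched.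

Step 26
Reactants: 41 C8 alcohol
Product: 42 8-O-methacrylate 15-O-TBS ether
Conditions: methacrylic anhydride, DMAP, Et3N, CH2Cl2, 0 °C to rt
Reagents that add atoms: methacrylic anhydride (C=C(C)C(=O)OC(=O)C(C)=C)
Why: DMAP-catalysed acylation of the secondary C8 hydroxyl retains configuration, and no other free hydroxyl is present.

Step 27
Reactants: 42 8-O-methacrylate 15-O-TBS ether
Product: 43 15-alcohol (1(10)E,4Z-diene)
Conditions: HF·pyridine, pyridine, THF, 0 °C
Reagents that add atoms: none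
Why: buffered fluoride removes the primary silyl ether before the acid-sensitive epoxide exists, without ester migration or Michael addition.

Step 28
Reactants: 43 15-alcohol
Product: 44 target (1R,10R-epoxide)
Conditions: mCPBA (1.05 equiv), NaHCO3, CH2Cl2, −20 to 0 °C
Reagents that add atoms: 3-chloroperoxybenzoic acid (OOC(=O)c1cccc(Cl)c1)
Why: in this Prilezhaev epoxidation the trialkyl 1(10) alkene should react far faster than the 4,5-alkene (deactivated by three allylic oxygen substituents) and the two acrylates, and attack on the exposed outer face of the E-alkene should give the trans (1R,10R) epoxide by substrate control.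

**Compound list**

1 | but-2-yn-1-ol | CC#CCO | starting material
2 | 1-[(but-2-yn-1-yloxy)methyl]-4-methoxybenzene | CC#CCOCc1ccc(OC)cc1 | intermediate
3 | chlorobis(cyclopentadienyl)[(2E)-4-(4-methoxybenzyloxy)but-2-en-2-yl]zirconium | Cl[Zr](/C(C)=C/COCc1ccc(OC)cc1)(C1C=CC=C1)C1C=CC=C1 | intermediate
4 | 1-({[(2E)-3-iodobut-2-en-1-yl]oxy}methyl)-4-methoxybenzene | I/C(C)=C/COCc1ccc(OC)cc1 | intermediate
5 | ethyl (3S)-4-chloro-3-hydroxybutanoate | CCOC(=O)C[C@H](O)CCl | starting material
6 | ethyl [(2S)-oxiran-2-yl]acetate | CCOC(=O)C[C@H]1CO1 | intermediate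
7 | [(2Z)-4-(4-methoxybenzyloxy)but-2-en-2-yl]lithium | [Li]/C(C)=C/COCc1ccc(OC)cc1 | intermediate
8 | [(2E)-4-(4-methoxybenzyloxy)but-2-en-2-yl]magnesium bromide | Br[Mg]/C(C)=C/COCc1ccc(OC)cc1 | intermediate
9 | ethyl (3R,5E)-3-hydroxy-7-[(4-methoxybenzyl)oxy]-5-methylhept-5-enoate | CCOC(=O)C[C@H](O)C/C(C)=C/COCc1ccc(OC)cc1 | intermediate
10 | tert-butyl bromoacetate | CC(C)(C)OC(=O)CBr | starting material
11 | dilithium alkoxide enolate of 9 | CCOC(O[Li])=C[C@H](O[Li])C/C(C)=C/COCc1ccc(OC)cc1 | intermediate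
12 | 4-tert-butyl 1-ethyl (2R)-2-[(1R,3E)-1-hydroxy-5-[(4-methoxybenzyl)oxy]-3-methylpent-3-en-1-yl]butanedioate (7,8-anti) | CCOC(=O)[C@H](CC(=O)OC(C)(C)C)[C@H](O)C/C(C)=C/COCc1ccc(OC)cc1 | intermediate
13 | C8 2-naphthylmethyl ether of 12 | CCOC(=O)[C@H](CC(=O)OC(C)(C)C)[C@H](OCc1ccc2ccccc2c1)C/C(C)=C/COCc1ccc(OC)cc1 | intermediate
14 | tert-butyl (3R,4R,6E)-3-formyl-8-[(4-methoxybenzyl)oxy]-6-methyl-4-(naphthalen-2-ylmethoxy)oct-6-enoate (C6 aldehyde) | O=C[C@H](CC(=O)OC(C)(C)C)[C@H](OCc1ccc2ccccc2c1)C/C(C)=C/COCc1ccc(OC)cc1 | intermediate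
15 | 2,2,6-trimethyl-4H-1,3-dioxin-4-one | CC1=CC(=O)OC(C)(C)O1 | starting material
16 | lithium dienolate of 15 | C=C1C=C(O[Li])OC(C)(C)O1 | intermediate
17 | 2,2-dimethyl-6-methylidene-4-(trimethylsilyloxy)-1,3-diox-4-ene | C=C1C=C(O[Si](C)(C)C)OC(C)(C)O1 | intermediate
18 | δ-hydroxy dioxinone: dioxinone–C5H2–C6H(OH)–C7H(CH2CO2tBu)–C8H(ONAP)–C9H2–C10(Me)=C1H–C2H2OPMB (6,7-syn, 7,8-anti, 1(10)E) | CC1(C)OC(=CC(=O)O1)C[C@@H](O)[C@H](CC(=O)OC(C)(C)C)[C@H](OCc1ccc2ccccc2c1)C/C(C)=C/COCc1ccc(OC)cc1 | intermediate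
19 | C6 triethylsilyl ether of 18 | CC1(C)OC(=CC(=O)O1)C[C@@H](O[Si](CC)(CC)CC)[C@H](CC(=O)OC(C)(C)C)[C@H](OCc1ccc2ccccc2c1)C/C(C)=C/COCc1ccc(OC)cc1 | intermediate
20 | C2 allylic alcohol (19 without PMB) | CC1(C)OC(=CC(=O)O1)C[C@@H](O[Si](CC)(CC)CC)[C@H](CC(=O)OC(C)(C)C)[C@H](OCc1ccc2ccccc2c1)C/C(C)=C/CO | intermediate
21 | acylketene from 20 (O=C=C3H–C4(=O)–C5H2–) | O=C=CC(=O)C[C@@H](O[Si](CC)(CC)CC)[C@H](CC(=O)OC(C)(C)C)[C@H](OCc1ccc2ccccc2c1)C/C(C)=C/CO | intermediate
22 | twelve-membered β-keto lactone (6-OTES, 7-CH2CO2tBu, 8-ONAP, 1(10)E) | O=C1CC(=O)C[C@@H](O[Si](CC)(CC)CC)[C@H](CC(=O)OC(C)(C)C)[C@H](OCc2ccc3ccccc3c2)C/C(C)=C/CO1 | intermediate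
23 | α-diazo β-keto lactone (diazo at C3) | O=C1C(=[N+]=[N-])C(=O)C[C@@H](O[Si](CC)(CC)CC)[C@H](CC(=O)OC(C)(C)C)[C@H](OCc2ccc3ccccc3c2)C/C(C)=C/CO1 | intermediate
24 | α-(4-methoxybenzyloxy) β-keto lactone (C3 epimers) | O=C1C(OCc2ccc(OC)cc2)C(=O)C[C@@H](O[Si](CC)(CC)CC)[C@H](CC(=O)OC(C)(C)C)[C@H](OCc2ccc3ccccc3c2)C/C(C)=C/CO1 | intermediate
25 | ten-membered C4 ketone: 3-OPMB (epimers), 6-OTES, 7-CH2CO2tBu, 8-ONAP, 10-methyl, 1(10)E | O(Cc1ccc2ccccc2c1)[C@@H]1C/C(C)=C/CC(OCc2ccc(OC)cc2)C(=O)C[C@@H](O[Si](CC)(CC)CC)[C@@H]1CC(=O)OC(C)(C)C | intermediate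
26 | potassium C4(O)=C5 enolate of 25 | O(Cc1ccc2ccccc2c1)[C@@H]1C/C(C)=C/CC(OCc2ccc(OC)cc2)/C(O[K])=C\[C@@H](O[Si](CC)(CC)CC)[C@@H]1CC(=O)OC(C)(C)C | intermediate
27 | C4 enol triflate (4E, 1(10)E) | O(Cc1ccc2ccccc2c1)[C@@H]1C/C(C)=C/CC(OCc2ccc(OC)cc2)/C(OS(=O)(=O)C(F)(F)F)=C\[C@@H](O[Si](CC)(CC)CC)[C@@H]1CC(=O)OC(C)(C)C | intermediate
28 | C6 hydroxy tert-butyl ester (27 without TES) | O(Cc1ccc2ccccc2c1)[C@@H]1C/C(C)=C/CC(OCc2ccc(OC)cc2)/C(OS(=O)(=O)C(F)(F)F)=C\[C@@H](O)[C@@H]1CC(=O)OC(C)(C)C | intermediate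
29 | 6,12-olide enol triflate (trans-fused γ-lactone) | O(Cc1ccc2ccccc2c1)[C@@H]1C/C(C)=C/CC(OCc2ccc(OC)cc2)/C(OS(=O)(=O)C(F)(F)F)=C\[C@H]2OC(=O)C[C@@H]21 | intermediate
30 | (tributylstannyl)methanol | OC[Sn](CCCC)(CCCC)CCCC | starting material
31 | 15-hydroxy lactone (3-OPMB, 8-ONAP, 4Z, 1(10)E) | O(Cc1ccc2ccccc2c1)[C@@H]1C/C(C)=C/CC(OCc2ccc(OC)cc2)/C(CO)=C\[C@H]2OC(=O)C[C@@H]21 | intermediate
32 | 15-O-TBS ether of 31 | O(Cc1ccc2ccccc2c1)[C@@H]1C/C(C)=C/CC(OCc2ccc(OC)cc2)/C(CO[Si](C)(C)C(C)(C)C)=C\[C@H]2OC(=O)C[C@@H]21 | intermediate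
33 | lithium enolate of lactone 32 | O(Cc1ccc2ccccc2c1)[C@@H]1C/C(C)=C/CC(OCc2ccc(OC)cc2)/C(CO[Si](C)(C)C(C)(C)C)=C\[C@H]2OC(O[Li])=C[C@@H]21 | intermediate
34 | C11 dimethylaminomethyl lactone (Mannich base) | O(Cc1ccc2ccccc2c1)[C@@H]1C/C(C)=C/CC(OCc2ccc(OC)cc2)/C(CO[Si](C)(C)C(C)(C)C)=C\[C@H]2OC(=O)C(CN(C)C)[C@@H]21 | intermediate
35 | trimethylammonium iodide of 34 | O(Cc1ccc2ccccc2c1)[C@@H]1C/C(C)=C/CC(OCc2ccc(OC)cc2)/C(CO[Si](C)(C)C(C)(C)C)=C\[C@H]2OC(=O)C(C[N+](C)(C)C)[C@@H]21.[I-] | intermediate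
36 | α-methylene lactone (3-OPMB, 8-ONAP, 15-OTBS) | O(Cc1ccc2ccccc2c1)[C@@H]1C/C(C)=C/CC(OCc2ccc(OC)cc2)/C(CO[Si](C)(C)C(C)(C)C)=C\[C@H]2OC(=O)C(=C)[C@@H]21 | intermediate
37 | C3 allylic alcohol (C3 epimers) | O(Cc1ccc2ccccc2c1)[C@@H]1C/C(C)=C/CC(O)/C(CO[Si](C)(C)C(C)(C)C)=C\[C@H]2OC(=O)C(=C)[C@@H]21 | intermediate
38 | C3 enone | O(Cc1ccc2ccccc2c1)[C@@H]1C/C(C)=C/CC(=O)/C(CO[Si](C)(C)C(C)(C)C)=C\[C@H]2OC(=O)C(=C)[C@@H]21 | intermediate
39 | (3S)-allylic alcohol | O(Cc1ccc2ccccc2c1)[C@@H]1C/C(C)=C/C[C@H](O)/C(CO[Si](C)(C)C(C)(C)C)=C\[C@H]2OC(=O)C(=C)[C@@H]21 | intermediate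
40 | 3-O-acetate of 39 | O(Cc1ccc2ccccc2c1)[C@@H]1C/C(C)=C/C[C@H](OC(C)=O)/C(CO[Si](C)(C)C(C)(C)C)=C\[C@H]2OC(=O)C(=C)[C@@H]21 | intermediate
41 | C8 alcohol (3-OAc, 15-OTBS) | O[C@@H]1C/C(C)=C/C[C@H](OC(C)=O)/C(CO[Si](C)(C)C(C)(C)C)=C\[C@H]2OC(=O)C(=C)[C@@H]21 | intermediate
42 | 8-O-methacrylate 15-O-TBS ether | C=C(C)C(=O)O[C@@H]1C/C(C)=C/C[C@H](OC(C)=O)/C(CO[Si](C)(C)C(C)(C)C)=C\[C@H]2OC(=O)C(=C)[C@@H]21 | intermediate
43 | 15-alcohol, 1(10)E,4Z-diene (deoxy precursor of the target) | C=C(C)C(=O)O[C@@H]1C/C(C)=C/C[C@H](OC(C)=O)/C(CO)=C\[C@H]2OC(=O)C(=C)[C@@H]21 | intermediate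
44 | CNP0319155.1 | C=C(C)C(=O)O[C@@H]1C[C@@]2(C)O[C@@H]2C[C@H](OC(C)=O)/C(CO)=C\[C@H]2OC(=O)C(=C)[C@@H]21 | target

**Totals and risks**

Total step count: 28. Longest linear sequence: 26 steps (from 1 through steps 1, 2, 4–7 and 9–28).

Most likely to fail:

1. Step 15 (ring contraction). The palladium enolate may be protonated, or the π-allyl may lose a β-hydrogen, before the strained ten-membered ring closes, so that decarboxylation occurs without ring contraction. Fallback with known chemistry, setting out from 20 and returning at 25: methyl chloroformate/pyridine converts 20 into the allylic methyl carbonate F1. Heating F1 with 2,2,2-trichloroethanol in toluene at 110 °C opens the dioxinone through its acylketene to the trichloroethyl β-keto ester F2. Diazo transfer gives the diazo ester F3, and Rh2(OAc)4 with 4-methoxybenzyl alcohol gives the α-alkoxy β-keto ester F4. Pd2(dba)3/dppe in dilute THF then ionises the carbonate, and the doubly stabilised carbon nucleophile closes the ten-membered ring directly (intramolecular Tsuji–Trost alkylation) to the ring β-keto ester F5. Zn/AcOH removes the trichloroethyl group and the β-keto acid decarboxylates to 25.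

2. Step 16 (enol triflate). Enolisation may go toward C3, the ring-trans enolate may form, or the C6 silyloxy group may be eliminated from the enolate. Fallback setting out from 25 and returning at 31: a Wittig reaction with methoxymethylenetriphenylphosphorane gives the enol ether F6. PhSeCl followed by aqueous NaHCO3 gives the α-phenylselanyl aldehyde F7. H2O2/pyridine then causes selenoxide syn-elimination, away from the oxygen-bearing C3, to the enal F8, in which the formyl group should sit trans to C6. Luche reduction gives the allylic alcohol F9, and CSA/MeOH as in step 17 removes the TES group and closes the lactone to 31.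

3. Step 28 (epoxidation). Facial selectivity on the 1(10) alkene may be poor, or the free C15 hydroxyl may direct the peracid to the 4,5-alkene. Fallback setting out from 42 and returning at 44: Shi epoxidation (D-fructose-derived ketone, Oxone, buffered MeCN/dimethoxymethane/H2O, 0 °C) of the silyl ether 42 gives the epoxy silyl ether F10 under reagent control, with no free hydroxyl present. HF·pyridine/pyridine then gives 44.

Further compounds
F1 | step 15 | C2 methyl carbonate of 20 | CC1(C)OC(=CC(=O)O1)C[C@@H](O[Si](CC)(CC)CC)[C@H](CC(=O)OC(C)(C)C)[C@H](OCc1ccc2ccccc2c1)C/C(C)=C/COC(=O)OC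
F2 | step 15 | acyclic 2,2,2-trichloroethyl β-keto ester with the allylic methyl carbonate | ClC(Cl)(Cl)COC(=O)CC(=O)C[C@@H](O[Si](CC)(CC)CC)[C@H](CC(=O)OC(C)(C)C)[C@H](OCc1ccc2ccccc2c1)C/C(C)=C/COC(=O)OC
F3 | step 15 | α-diazo derivative of F2 | ClC(Cl)(Cl)COC(=O)C(=[N+]=[N-])C(=O)C[C@@H](O[Si](CC)(CC)CC)[C@H](CC(=O)OC(C)(C)C)[C@H](OCc1ccc2ccccc2c1)C/C(C)=C/COC(=O)OC
F4 | step 15 | α-(4-methoxybenzyloxy) β-keto ester (C3 epimers) | ClC(Cl)(Cl)COC(=O)C(OCc1ccc(OC)cc1)C(=O)C[C@@H](O[Si](CC)(CC)CC)[C@H](CC(=O)OC(C)(C)C)[C@H](OCc1ccc2ccccc2c1)C/C(C)=C/COC(=O)OC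
F5 | step 15 | ten-membered ring β-keto ester (C3 bears OPMB and CO2CH2CCl3) | O(Cc1ccc2ccccc2c1)[C@@H]1C/C(C)=C/CC(OCc2ccc(OC)cc2)(C(=O)OCC(Cl)(Cl)Cl)C(=O)C[C@@H](O[Si](CC)(CC)CC)[C@@H]1CC(=O)OC(C)(C)C
F6 | step 16 | C4 methoxymethylidene enol ether | O(Cc1ccc2ccccc2c1)[C@@H]1C/C(C)=C/CC(OCc2ccc(OC)cc2)C(=COC)C[C@@H](O[Si](CC)(CC)CC)[C@@H]1CC(=O)OC(C)(C)C
F7 | step 16 | C4 formyl C4 phenylselanyl compound | O(Cc1ccc2ccccc2c1)[C@@H]1C/C(C)=C/CC(OCc2ccc(OC)cc2)C(C=O)([Se]c2ccccc2)C[C@@H](O[Si](CC)(CC)CC)[C@@H]1CC(=O)OC(C)(C)C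
F8 | step 16 | C15 enal (4E ring alkene) | O(Cc1ccc2ccccc2c1)[C@@H]1C/C(C)=C/CC(OCc2ccc(OC)cc2)/C(C=O)=C\[C@@H](O[Si](CC)(CC)CC)[C@@H]1CC(=O)OC(C)(C)C
F9 | step 16 | C15 allylic alcohol with 6-OTES and tert-butyl ester | O(Cc1ccc2ccccc2c1)[C@@H]1C/C(C)=C/CC(OCc2ccc(OC)cc2)/C(CO)=C\[C@@H](O[Si](CC)(CC)CC)[C@@H]1CC(=O)OC(C)(C)C
F10 | step 28 | 15-O-TBS ether of the target | C=C(C)C(=O)O[C@@H]1C[C@@]2(C)O[C@@H]2C[C@H](OC(C)=O)/C(CO[Si](C)(C)C(C)(C)C)=C\[C@H]2OC(=O)C(=C)[C@@H]21
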